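Remark: the target has no stereocentre, stereogenic axis or stereogenic double bond, so its SMILES defines one achiral compound and no stereocontrol is needed. Divarinol (5-propylresorcinol) and olivetolic acid are assumed to be catalogue compounds.

Stenosporic acid is a depside, and the plan cuts ring A (the 2-hydroxy-4-methoxy-6-propylphenyl ring) from the ester carbonyl at the C1′–C(=O) bond. A three-component palladium-catalysed carbonylative esterification joins iodoarene 3 (ring A), carbon monoxide (the ester carbon) and the 4-OH of benzyl olivetolate 5 (ring B), building the whole depside skeleton in one operation. It exploits two features: C1′ is the ring carbon para to O-4′ and ortho to O-2′, so iodination of symmetric divarinol dimethyl ether marks it unambiguously, and the 2-OH of ring B is tied up by hydrogen bonding to its ester, leaving only O-4 free. Boron trichloride then removes the chelated 2′-O-methyl and the benzyl ester together.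

Key step: step 4

Step 1
Reactants: 1 divarinol (5-propylbenzene-1,3-diol)
Product: 2 1,3-dimethoxy-5-propylbenzene
Conditions: MeI (3 equiv), K2CO3 (3 equiv), acetone, reflux
Reagents that add atoms: iodomethane, CI
Why: Williamson ether synthesis, in which carbonate ionises both phenols and the phenoxides are methylated by SN2 on iodomethane to give the symmetric dimethyl ether.

Step 2
Reactants: 2 1,3-dimethoxy-5-propylbenzene
Product: 3 2-iodo-1,5-dimethoxy-3-propylbenzene
Conditions: NIS (1.05 equiv), TFA (10 mol %), MeCN, 0 °C to rt
Reagents that add atoms: N-iodosuccinimide, O=C1CCC(=O)N1I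
Why: Electrophilic aromatic iodination (SEAr) with acid-activated NIS should go para to one methoxy and ortho to the other rather than between the two methoxy groups, and because C4 and C6 of 2 are identical by symmetry a single mono-iodide is expected.

Step 3
Reactants: 4 olivetolic acid (2,4-dihydroxy-6-pentylbenzoic acid)
Product: 5 benzyl olivetolate (benzyl 2,4-dihydroxy-6-pentylbenzoate)
Conditions: BnBr (1.05 equiv), KHCO3 (1.1 equiv), DMF, rt
Reagents that add atoms: benzyl bromide, BrCc1ccccc1
Why: Carboxylate O-alkylation (SN2), in which bicarbonate ionises only the carboxylic acid and not the phenols, so the benzyl ester should form with both hydroxyls left free, and room temperature avoids decarboxylation of the β-resorcylic acid.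

Step 4
Reactants: 3 2-iodo-1,5-dimethoxy-3-propylbenzene, 5 benzyl olivetolate, 6 carbon monoxide
Product: 9 benzyl 4-[(2,4-dimethoxy-6-propylbenzoyl)oxy]-2-hydroxy-6-pentylbenzoate, via arylpalladium iodide 7 (not isolated), via aroylpalladium iodide 8 (not isolated)
Conditions: Pd(OAc)2 (5 mol %), Xantphos (7.5 mol %), Et3N (2.5 equiv), CO (1 atm), toluene, 90 °C
Reagents that add atoms: carbon monoxide (compound 6), [C-]#[O+]
Why: Palladium-catalysed carbonylative esterification (aryloxycarbonylation of an aryl iodide, a Heck-type carbonylation): Pd(0)/Xantphos inserts into the C–I bond of 3 to give arylpalladium iodide 7, migratory insertion of CO forms the C1′–C(=O) bond in aroylpalladium iodide 8, and the triethylammonium phenoxide of 5 attacks 8 so that C–O reductive elimination releases 9 and Pd(0). The closest known reaction type is the phenoxycarbonylation of ortho-substituted aryl iodides at 1 atm CO with wide-bite-angle bisphosphines. No ring is closed and no stereocentre is formed. The selectivity needed is O-4 over O-2 of 5, secured because the 2-OH is hydrogen-bonded to and flanked by the benzyl ester, whereas the 4-OH is the more acidic and unhindered phenol, as in the usual acylations of such 2,4-dihydroxybenzoates. The iodide (rather than a bromide) is chosen to ease oxidative addition at the electron-rich, doubly ortho-substituted ring, and the hindered aryl ester formed should resist further attack by phenoxide or amine.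

Step 5
Reactants: 9 benzyl 4-[(2,4-dimethoxy-6-propylbenzoyl)oxy]-2-hydroxy-6-pentylbenzoate
Product: 11 stenosporic acid, via boron chelate 10 (not isolated)
Conditions: BCl3 (5 equiv), C6HMe5 (3 equiv), CH2Cl2, −78 → 0 °C; then H2O
Reagents that add atoms: none
Why: Chelation-controlled Lewis acid ether cleavage, in which BCl3 held between the depside carbonyl and the 2′-methoxy oxygen should cleave only that methyl ether (the 4′-OMe has no chelate) while the same reagent debenzylates the salicylate-type benzyl ester with pentamethylbenzene trapping the benzyl cation, the aryl ester link being inert to BCl3 at or below 0 °C, and aqueous work-up hydrolyses boron chelate 10 to the free phenol and acid.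

Compound list
1 | divarinol (5-propylbenzene-1,3-diol) | CCCc1cc(O)cc(O)c1 | starting material
2 | 1,3-dimethoxy-5-propylbenzene | CCCc1cc(OC)cc(OC)c1 | intermediate
3 | 2-iodo-1,5-dimethoxy-3-propylbenzene | CCCc1cc(OC)cc(OC)c1I | intermediate
4 | olivetolic acid (2,4-dihydroxy-6-pentylbenzoic acid) | CCCCCc1cc(O)cc(O)c1C(=O)O | starting material
5 | benzyl olivetolate (benzyl 2,4-dihydroxy-6-pentylbenzoate) | CCCCCc1cc(O)cc(O)c1C(=O)OCc1ccccc1 | intermediate
6 | carbon monoxide | [C-]#[O+] | starting material
7 | (2,4-dimethoxy-6-propylphenyl)palladium(II) iodide, Xantphos-ligated (ligand not drawn) | CCCc1cc(OC)cc(OC)c1[Pd]I | intermediate (not isolated)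
8 | (2,4-dimethoxy-6-propylbenzoyl)palladium(II) iodide, Xantphos-ligated (ligand not drawn) | CCCc1cc(OC)cc(OC)c1C(=O)[Pd]I | intermediate (not isolated)
9 | benzyl 4-[(2,4-dimethoxy-6-propylbenzoyl)oxy]-2-hydroxy-6-pentylbenzoate | CCCCCc1cc(OC(=O)c2c(OC)cc(OC)cc2CCC)cc(O)c1C(=O)OCc1ccccc1 | intermediate
10 | boron chelate: ring A as 2′-O-dichloroboryl ether, ring B closed as a 2-chloro-1,3,2-benzodioxaborin-4-one | CCCCCc1cc(OC(=O)c2c(OB(Cl)Cl)cc(OC)cc2CCC)cc2OB(Cl)OC(=O)c12 | intermediate (not isolated)
11 | stenosporic acid (2-hydroxy-4-[(2-hydroxy-4-methoxy-6-propylbenzoyl)oxy]-6-pentylbenzoic acid) | CCCCCc1cc(OC(=O)c2c(O)cc(OC)cc2CCC)cc(O)c1C(=O)O | target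

Total step count: 5
Longest linear sequence: 4 steps (1 → 2 → 3 → 9 → 11; steps 1, 2, 4 and 5)

Steps most likely to fail

Step 4. Oxidative addition and CO insertion at the electron-rich, doubly ortho-substituted iodoarene may be slow, so that hydrodeiodination or catalyst decomposition competes, and some acylation at the chelated 2-OH cannot be excluded. The fallback sets out from 3 and builds the aryl–carbonyl bond and the ester bond in separate, classical operations. Iodine–lithium exchange (n-BuLi, THF, −78 °C) should give (2,4-dimethoxy-6-propylphenyl)lithium F1. Carboxylation in the same flask with CO2 and acidic work-up should give 2,4-dimethoxy-6-propylbenzoic acid F2. Trifluoroacetic anhydride in toluene at rt should turn F2 into the mixed anhydride 2,4-dimethoxy-6-propylbenzoic trifluoroacetic anhydride F3, which should acylate the 4-OH of 5 in the same pot. The fallback comes back to the route at 9.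

Step 5. Debenzylation may be incomplete, the 4′-OMe may be cleaved as well, or the electron-rich rings may be C-benzylated. The fallback sets out from 9 and separates the two unmaskings. Hydrogenolysis (H2, 1 atm, 10% Pd/C, EtOAc, rt) should remove only the benzyl group and give 4-[(2,4-dimethoxy-6-propylbenzoyl)oxy]-2-hydroxy-6-pentylbenzoic acid F4. With no benzyl cation left to handle, BCl3 alone (3 equiv, CH2Cl2, −78 → 0 °C, then H2O) should cleave the chelated 2′-OMe. The fallback comes back to the route at boron chelate 10 and hence at 11.

Step 2. Over-iodination, iodination between the two methoxy groups, or acid-promoted loss of iodine may reduce the amount of clean mono-iodide. The fallback sets out from 2 and installs the halogen in two stages. Bromination with NBS in MeCN (0 °C to rt), expected to be para-selective and to stop at the mono-bromide, should give 2-bromo-1,5-dimethoxy-3-propylbenzene F5. A copper-catalysed aromatic Finkelstein exchange (CuI, NaI, trans-N,N′-dimethylcyclohexane-1,2-diamine, dioxane, 110 °C) should then convert F5 into the iodide. The fallback comes back to the route at 3.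

Further compounds
F1 | step 4 | (2,4-dimethoxy-6-propylphenyl)lithium | [Li]c1c(CCC)cc(OC)cc1OC
F2 | step 4 | 2,4-dimethoxy-6-propylbenzoic acid | CCCc1cc(OC)cc(OC)c1C(=O)O
F3 | step 4 | 2,4-dimethoxy-6-propylbenzoic trifluoroacetic anhydride | CCCc1cc(OC)cc(OC)c1C(=O)OC(=O)C(F)(F)F
F4 | step 5 | 4-[(2,4-dimethoxy-6-propylbenzoyl)oxy]-2-hydroxy-6-pentylbenzoic acid | CCCCCc1cc(OC(=O)c2c(OC)cc(OC)cc2CCC)cc(O)c1C(=O)O
F5 | step 2 | 2-bromo-1,5-dimethoxy-3-propylbenzene | CCCc1cc(OC)cc(OC)c1Br
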